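The numbers of this flask are made up.

I decide to rank these set-ups by one number before I look at any run, so here are the flasks and the cycle.

| setting | theta | gamma | alpha | delta |
|---|---|---|---|---|
| substrate | 0.050 M | 0.050 M | 0.050 M | 0.050 M |
| coupling partner | 0.500 equiv (fed, over 16.0 h) | 0.500 equiv | 0.500 equiv | 0.500 equiv |
| free catalyst | 2.5 mol% | 2.5 mol% | 2.5 mol% | 2.5 mol% |
| time | 20 h | 20 h |  | 20 h |
| remark | a stirred flask in which coupling partner is dosed at a steady rate over 16.0 h without added volume, worked up at 20 h | plug flow through a tube for 20 h, no back-mixing | one stirred flow tank at steady state, fed with the mixture as stated, mean residence time 20 h | everything together in a closed stirred flask, run for 20 h |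

    catalyst intermediate B ⇌ by-product + catalyst intermediate C (K1 = 0.321 M, k1 = 0.00605 /s)
    catalyst intermediate C ⇌ free catalyst + target (K2 = 0.0565 M, k2 = 0.0173 /s)
    coupling partner + catalyst intermediate A ⇌ catalyst intermediate B (K3 = 59 /M, k3 = 0.663 /M/s)
    substrate + free catalyst → catalyst intermediate A (k4 = 0.248 /M/s)

1. the set-up with the highest amount of target at the outlet or at the end, in percent of the substrate put in ("none" if the first two lie within 2 percentage points) (theta / gamma / alpha / delta / none)
2. amount of target at the outlet or at the end, in percent of the substrate put in, theta
3. amount of target at the outlet or at the end, in percent of the substrate put in, gamma
4. amount of target at the outlet or at the end, in percent of the substrate put in, alpha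
5. amount of target at the outlet or at the end, in percent of the substrate put in, delta

- the stated concentrations are those of everything mixed, before any reaction; amounts are the same in each set-up
- the feed brings no volume worth counting
- run time (theta): 20 h

The coupling partner is charged at 0.500 equiv, so it is the limiting reagent, and target stops at 50.0% of the substrate charge. The question is how much of that charge each vessel converts.

I solve one end first, with coupling partner scarce. The catalyst then waits as catalyst intermediate A, its resting state, and the coupling partner decays pseudo-first-order. But the return of catalyst intermediate B to coupling partner and catalyst intermediate A runs at 0.0112 /s, faster than its forward step at 0.00605 /s, so 35.0% of encounters pass. The coupling partner therefore decays at 1.04 /h. That rate times the 20 h on offer is the quantity I carry, the coupling number, which counts the coupling-partner lifetimes a vessel grants (a Damköhler number): 20.9.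

At the other end, at the start, I set the net flows through the cycle equal and count every form of the catalyst: for each catalyst intermediate A I reckon 0.959 of catalyst intermediate B, 0.335 of catalyst intermediate C and 0.468 of free catalyst, so catalyst intermediate A has a share of 36.2%. Joining the ends, this share held throughout gives a floor of 7.56.

In gamma and delta, the fraction of coupling partner left is the exponential of minus the number, so target reaches 50.0%. In theta, I reckon that 5.99% of the charge stands unconverted when the feed ends, and it decays until the end, giving 50.0%. In alpha, the fraction left is one over one plus the number, which gives 47.7%, and the floor gives 44.2%. One number is enough for the batch and tube set-ups, while alpha needs the floor beside it. The top two lie within 2 percentage points, so I name none.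

The forecast also says none, because “the top two cannot be separated”. It gives 49.8% for theta, 49.9% for gamma, 47.2% for alpha and 49.9% for delta. Its alpha differs slightly from my 47.7%.

The simulation gives none, with 49.9% for theta, 50.0% for gamma, 47.1% for alpha and 50.0% for delta.

The coupling partner carries this outcome: its shrinking supply is the main reason, for without it target in gamma rises from 50.0% to 98.7%, which is 97% of what is missing. The margin in time is wide, since gamma has moved by 5 points at 4.16 h. The coupling number contains no equivalents, so at 0.300 equiv it stays 20.9 and predicts 30.0%. That neighbour of gamma ends at 30.0% target, with 67.5% of the substrate left.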